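**Retrosynthetic overview**
- The target is reached by hydrogenolysis of its bis(benzyl) ether. The bond between the quaternary furanone carbon (C2 of the furan-2-carboxylate) and the benzylic CH2 is made just before, by catalyst-controlled C-benzylation of a racemic 2-H furanone with a 6-(chloromethyl)chroman-3-ol; this sets the quaternary centre.
- The dihydropyran ring of the chroman (O1, C2, C3, C4, C4a, C8a) is never closed as such. It grows from the five-membered oxolane ring of a 1-oxaspiro[4.5]deca-6,9-dien-8-one (O1, C2, C3, C4 and the spiro carbon) when C4 migrates from the spiro carbon to the neighbouring ring carbon after LiCH2Cl has added to the ketone.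
- Enabling feature: in the chroman, O1 sits on C8a para to C6 (which carries the benzylic carbon) and C4 sits on C4a ortho to C8a. C8a can therefore be a spiro carbon bearing O1 and C4, C6 the dienone carbonyl, and O1 stabilises the cation left when C4 shifts.
- The spirodienone comes from dearomatising spirocyclisation (PhI(OAc)2) of a phenol diol made with MeMgBr from methyl (R)-4-hydroxyphenyllactate, which supplies the (R)-carbinol. The furanone comes from aldol–lactonisation of a 3,4-bis(benzyloxy)phenylpyruvate with methyl glyoxylate, then O-methylation.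
- Ring order: oxolane (spiro) → dihydropyran with re-formed benzene ring; the furanone is built separately; the halves are joined in step 8.

Key step: step 3

Assumption: 1 is bought as the (R)-enantiomer (otherwise made from D-tyrosine by diazotisation with retention and esterification); methyl glyoxylate is cracked fresh from its commercial methyl hemiacetal.

**Step 1**
Reactants: 1 methyl (2R)-2-hydroxy-3-(4-hydroxyphenyl)propanoate
Product: 2 (2R)-1-(4-hydroxyphenyl)-3-methylbutane-2,3-diol
Conditions: MeMgBr (5 equiv), THF, 0 °C → rt; aq NH4Cl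
Reagents that add atoms: methylmagnesium bromide, C[Mg]Br
Why: Double Grignard addition to the ester after deprotonation of both hydroxyls should give the tertiary carbinol, the alkoxide next to the carbonyl suppressing enolisation so that the (R)-centre is kept.

**Step 2**
Reactants: 2 (2R)-1-(4-hydroxyphenyl)-3-methylbutane-2,3-diol
Product: 3 (3R)-3-hydroxy-2,2-dimethyl-1-oxaspiro[4.5]deca-6,9-dien-8-one
Conditions: PhI(OAc)2 (1.1 equiv), (CF3)2CHOH/CH2Cl2, 0 °C
Reagents that add atoms: none
Why: Oxidative dearomatisation of the phenol by the trivalent iodine reagent should give an aryloxy-λ3-iodane that is captured at the para carbon by the tertiary hydroxyl in a 5-exo ipso-spirocyclisation (the secondary hydroxyl could only form an oxetane), the (R)-carbinol being untouched and the spiro carbon not stereogenic.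

**Step 3**
Reactants: 3 (3R)-3-hydroxy-2,2-dimethyl-1-oxaspiro[4.5]deca-6,9-dien-8-one
Product: 5 (3R)-6-(chloromethyl)-2,2-dimethyl-3,4-dihydro-2H-chromen-3-ol, via spirocyclic chlorohydrin 4 (not isolated)
Conditions: ICH2Cl (3.5 equiv), MeLi·LiBr (3.2 equiv), THF, −78 °C; then HCl (4 M in 1,4-dioxane, 6 equiv), −78 → 0 °C
Reagents that add atoms: chloroiodomethane, ClCI
Why: Proposed new method: LiCH2Cl, made in the flask from ICH2Cl and MeLi·LiBr (the first equivalent of MeLi only deprotonates the C3 hydroxyl), should add 1,2 to the cross-conjugated ketone of 3 to give the tertiary bis-allylic chlorohydrin 4, and HCl should then ionise this carbinol to a cyclohexadienyl cation in which C4 shifts from the spiro carbon to the neighbouring cationic ring carbon and that carbon loses its proton, so that the benzene ring is re-formed with the former carbonyl carbon, now bearing CH2Cl, para to O1. The closest known reactions are the acid-promoted dienone–phenol rearrangement of 1-oxaspiro[4.5]deca-6,9-dien-8-ones to chroman-6-ols, the dienol–benzene rearrangement of tertiary 4,4-disubstituted cyclohexa-2,5-dienols and the 1,2-addition of halomethyllithium carbenoids to enones. The dihydropyran ring is not closed by a new bond from a chain: it arises from the five-membered oxolane ring by a 1,2-alkyl (Wagner–Meerwein) shift, a ring expansion by one carbon atom. No stereocentre is created, since the spiro carbon is not stereogenic, the cis and trans forms of 4 give the same cation and the (R)-carbinol from 1 lies outside all bonds that change. The step needs migration of carbon and not of oxygen, and ionisation of the C8 carbinol and not productive opening of the spiro ether; the first is secured because only the shift of C4 leaves a cation stabilised by O1 as an oxocarbenium ion, the second because opening of the spiro C–O bond is reversible and could only be followed by migration of the electron-poor CH2Cl group, while a hydride shift from CH2Cl would give a poorly stabilised α-chloro cation.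

**Step 4**
Reactants: 6 3,4-bis(benzyloxy)benzaldehyde; 7 methyl 2-[(tert-butoxycarbonyl)amino]-2-(dimethoxyphosphoryl)acetate
Product: 8 methyl (2Z)-3-[3,4-bis(benzyloxy)phenyl]-2-[(tert-butoxycarbonyl)amino]prop-2-enoate
Conditions: DBU (1.2 equiv), CH2Cl2, 0 °C → rt
Reagents that add atoms: none
Why: Horner–Wadsworth–Emmons olefination of the aldehyde with the phosphonoglycinate anion should give the (Z)-dehydroamino ester, a masked α-keto ester, with no stereocentre formed.

**Step 5**
Reactants: 8 methyl (2Z)-3-[3,4-bis(benzyloxy)phenyl]-2-[(tert-butoxycarbonyl)amino]prop-2-enoate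
Product: 10 methyl 3-[3,4-bis(benzyloxy)phenyl]-2-oxopropanoate, via free enamino ester 9 (not isolated)
Conditions: HCl (4 M in 1,4-dioxane), 0 °C → rt; then H2O/THF, rt
Reagents that add atoms: water, O
Why: Acidolysis of the carbamate frees the enamine, whose iminium tautomer is hydrolysed by water to the α-keto ester (enamide-to-ketone hydrolysis), the aryl benzyl ethers tolerating anhydrous HCl at room temperature.

**Step 6**
Reactants: 10 methyl 3-[3,4-bis(benzyloxy)phenyl]-2-oxopropanoate; 11 methyl glyoxylate
Product: 13 methyl 3-[3,4-bis(benzyloxy)phenyl]-4-hydroxy-5-oxo-2,5-dihydrofuran-2-carboxylate (racemic), via open-chain aldol adduct 12 (not isolated)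
Conditions: 11 (3 equiv), Et3N (1.1 equiv), CH2Cl2, 0 °C → rt; 1 M HCl work-up
Reagents that add atoms: none
Why: Crossed aldol–lactonisation: the easily formed enolate of 10 adds to the far more electrophilic, non-enolisable aldehyde 11 used in excess, the new alkoxide closes the γ-lactone on the pyruvate ester (5-exo-trig) and the 1,2-dicarbonyl enolises, the C2 centre being formed racemic and made planar again in step 8.

**Step 7**
Reactants: 13 methyl 3-[3,4-bis(benzyloxy)phenyl]-4-hydroxy-5-oxo-2,5-dihydrofuran-2-carboxylate (racemic)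
Product: 14 methyl 3-[3,4-bis(benzyloxy)phenyl]-4-methoxy-5-oxo-2,5-dihydrofuran-2-carboxylate (racemic)
Conditions: TMSCHN2 (2 M in hexanes, 1.5 equiv), toluene/MeOH, 0 °C
Reagents that add atoms: (trimethylsilyl)diazomethane, C[Si](C)(C)C=[N+]=[N-]
Why: Diazoalkane O-methylation selects the strongly acidic enol hydroxyl and needs no base, so the acidic C2–H is not alkylated.

**Step 8**
Reactants: 14 methyl 3-[3,4-bis(benzyloxy)phenyl]-4-methoxy-5-oxo-2,5-dihydrofuran-2-carboxylate (racemic); 5 (3R)-6-(chloromethyl)-2,2-dimethyl-3,4-dihydro-2H-chromen-3-ol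
Product: 15 methyl (2R)-3-[3,4-bis(benzyloxy)phenyl]-2-{[(3R)-3-hydroxy-2,2-dimethyl-3,4-dihydro-2H-chromen-6-yl]methyl}-4-methoxy-5-oxo-2,5-dihydrofuran-2-carboxylate
Conditions: chiral N-spiro bis(binaphthyl-2,2′-dimethylene)ammonium bromide with 3,4,5-trifluorophenyl groups at the 3,3′-positions of one binaphthyl (2 mol %; both binaphthyls of like configuration, in the sense that gives the (2R)-centre of 15), Cs2CO3 (1.5 equiv), toluene, −20 °C
Reagents that add atoms: none
Why: Asymmetric phase-transfer C-alkylation: Cs2CO3 removes the acidic C2–H of 14 to give a planar 2-oxidofuran (both enantiomers of 14 converge on it) whose ion pair with the chiral ammonium cation exposes one face of C2 to the reactive para-alkoxybenzylic chloride 5, as in the known enantioselective benzylation of phthalide-3-carboxylates and α-acyloxymalonates, so the quaternary centre is set under catalyst control (the remote carbinol of 5 has no say, and one calibration run settles which catalyst enantiomer is taken), attack at C2 rather than C4 being expected because C4 already carries OMe and only C2 alkylation keeps the conjugated butenolide.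

**Step 9**
Reactants: 15 methyl (2R)-3-[3,4-bis(benzyloxy)phenyl]-2-{[(3R)-3-hydroxy-2,2-dimethyl-3,4-dihydro-2H-chromen-6-yl]methyl}-4-methoxy-5-oxo-2,5-dihydrofuran-2-carboxylate
Product: 16 methyl (2R)-3-(3,4-dihydroxyphenyl)-2-{[(3R)-3-hydroxy-2,2-dimethyl-3,4-dihydro-2H-chromen-6-yl]methyl}-4-methoxy-5-oxo-2,5-dihydrofuran-2-carboxylate
Conditions: H2 (1 atm), Pd/C (10 wt %), EtOAc/MeOH, rt
Reagents that add atoms: none
Why: Hydrogenolysis of the two aryl benzyl ethers on Pd/C should free the catechol, while the hindered tetrasubstituted butenolide alkene, the aryl–O bond and the homobenzylic lactone C–O bond are not reduced under one atmosphere of H2 and both stereocentres are untouched.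

**Compound list**
1 | methyl (2R)-2-hydroxy-3-(4-hydroxyphenyl)propanoate | COC(=O)[C@H](O)Cc1ccc(O)cc1 | starting material
2 | (2R)-1-(4-hydroxyphenyl)-3-methylbutane-2,3-diol | CC(C)(O)[C@H](O)Cc1ccc(O)cc1 | intermediate
3 | (3R)-3-hydroxy-2,2-dimethyl-1-oxaspiro[4.5]deca-6,9-dien-8-one | O=C1C=CC2(C=C1)C[C@@H](O)C(C)(C)O2 | intermediate
4 | (3R)-8-(chloromethyl)-2,2-dimethyl-1-oxaspiro[4.5]deca-6,9-diene-3,8-diol (cis/trans at C8; present as its dilithium alkoxide before acidification; not isolated) | OC1(CCl)C=CC2(C=C1)C[C@@H](O)C(C)(C)O2 | intermediate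
5 | (3R)-6-(chloromethyl)-2,2-dimethyl-3,4-dihydro-2H-chromen-3-ol | ClCc1ccc2c(c1)C[C@@H](O)C(C)(C)O2 | intermediate
6 | 3,4-bis(benzyloxy)benzaldehyde | O=Cc1ccc(OCc2ccccc2)c(OCc2ccccc2)c1 | starting material
7 | methyl 2-[(tert-butoxycarbonyl)amino]-2-(dimethoxyphosphoryl)acetate (racemic) | COC(=O)C(NC(=O)OC(C)(C)C)P(=O)(OC)OC | starting material
8 | methyl (2Z)-3-[3,4-bis(benzyloxy)phenyl]-2-[(tert-butoxycarbonyl)amino]prop-2-enoate | COC(=O)/C(NC(=O)OC(C)(C)C)=C/c1ccc(OCc2ccccc2)c(OCc2ccccc2)c1 | intermediate
9 | methyl (2Z)-2-amino-3-[3,4-bis(benzyloxy)phenyl]prop-2-enoate (as hydrochloride; not isolated) | COC(=O)/C(N)=C/c1ccc(OCc2ccccc2)c(OCc2ccccc2)c1 | intermediate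
10 | methyl 3-[3,4-bis(benzyloxy)phenyl]-2-oxopropanoate | COC(=O)C(=O)Cc1ccc(OCc2ccccc2)c(OCc2ccccc2)c1 | intermediate
11 | methyl glyoxylate (methyl 2-oxoacetate) | COC(=O)C=O | starting material
12 | dimethyl 3-[3,4-bis(benzyloxy)phenyl]-2-hydroxy-4-oxopentanedioate (diastereomer mixture; not isolated) | COC(=O)C(O)C(c1ccc(OCc2ccccc2)c(OCc2ccccc2)c1)C(=O)C(=O)OC | intermediate
13 | methyl 3-[3,4-bis(benzyloxy)phenyl]-4-hydroxy-5-oxo-2,5-dihydrofuran-2-carboxylate (racemic) | COC(=O)C1OC(=O)C(O)=C1c1ccc(OCc2ccccc2)c(OCc2ccccc2)c1 | intermediate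
14 | methyl 3-[3,4-bis(benzyloxy)phenyl]-4-methoxy-5-oxo-2,5-dihydrofuran-2-carboxylate (racemic) | COC(=O)C1OC(=O)C(OC)=C1c1ccc(OCc2ccccc2)c(OCc2ccccc2)c1 | intermediate
15 | methyl (2R)-3-[3,4-bis(benzyloxy)phenyl]-2-{[(3R)-3-hydroxy-2,2-dimethyl-3,4-dihydro-2H-chromen-6-yl]methyl}-4-methoxy-5-oxo-2,5-dihydrofuran-2-carboxylate | COC(=O)[C@]1(Cc2ccc3c(c2)C[C@@H](O)C(C)(C)O3)OC(=O)C(OC)=C1c1ccc(OCc2ccccc2)c(OCc2ccccc2)c1 | intermediate
16 | methyl (2R)-3-(3,4-dihydroxyphenyl)-2-{[(3R)-3-hydroxy-2,2-dimethyl-3,4-dihydro-2H-chromen-6-yl]methyl}-4-methoxy-5-oxo-2,5-dihydrofuran-2-carboxylate | COC(=O)[C@]1(Cc2ccc3c(c2)C[C@@H](O)C(C)(C)O3)OC(=O)C(OC)=C1c1ccc(O)c(O)c1 | target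

**Step count and risks**
Total steps: 9. Longest linear sequence: 6 steps (steps 4, 5, 6, 7, 8, 9, from 6 and 7).

Steps most likely to fail:

1. Step 3 (proposed new method). The chlorohydrin may react otherwise than planned: closure to the spiro-epoxide before acidification followed by a hydride shift, ionisation at the spiro ether with loss of the ring, or solvolysis of the benzylic chloride under the acid. The fallback uses known chemistry and sets out from 3. Treatment of 3 with CF3CO2H in CH2Cl2 (acid-promoted dienone–phenol rearrangement, the same one-carbon ring expansion with the carbonyl oxygen kept) should give (3R)-2,2-dimethyl-3,4-dihydro-2H-chromene-3,6-diol F1. Phenol-selective triflation (PhNTf2, K2CO3, THF) gives (3R)-3-hydroxy-2,2-dimethyl-3,4-dihydro-2H-chromen-6-yl trifluoromethanesulfonate F2. Methoxycarbonylation (CO, MeOH, Pd(OAc)2, 1,3-bis(diphenylphosphino)propane, Et3N, DMF, 70 °C) gives methyl (3R)-3-hydroxy-2,2-dimethyl-3,4-dihydro-2H-chromene-6-carboxylate F3. Reduction with LiAlH4 in THF gives (3R)-6-(hydroxymethyl)-2,2-dimethyl-3,4-dihydro-2H-chromen-3-ol F4. Concentrated aqueous HCl in CH2Cl2 at 0 °C then converts only the para-alkoxybenzylic hydroxyl into the chloride, and the route is rejoined at 5.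

2. Step 8. The ambident furanolate may be alkylated at C4 instead of C2, or the ion pair may discriminate the two faces of C2 poorly. The fallback sets out from 5 and changes the mode of activation from ion pairing to a chiral metal-bound electrophile. Displacement of chloride with diethyl hydrogen phosphate and Cs2CO3 in DMF gives diethyl [(3R)-3-hydroxy-2,2-dimethyl-3,4-dihydro-2H-chromen-6-yl]methyl phosphate F5. Palladium-catalysed asymmetric benzylation of 14 with F5 through an η3-benzyl palladium intermediate follows (Pd2(dba)3 as zerovalent palladium source, (R,R)-N,N′-(cyclohexane-1,2-diyl)bis[2-(diphenylphosphanyl)benzamide], Cs2CO3, tert-butanol/1,4-dioxane). This reaction type is established for azlactones and 3-aryloxindoles with electron-rich benzylic phosphates. It returns to the route at 15.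

3. Step 2. The oxidised phenol may be captured intermolecularly (oligomers, solvent adducts) or over-oxidised instead of undergoing 5-exo ipso attack by the tertiary hydroxyl. The fallback sets out from 2 and changes the mechanism from a phenoxenium-type intermediate to an arene radical cation. Phenol-selective O-methylation (MeI, K2CO3, acetone) gives (2R)-1-(4-methoxyphenyl)-3-methylbutane-2,3-diol F6. PhI(OCOCF3)2 in (CF3)2CHOH/H2O at 0 °C should then oxidise the aryl ether, the tertiary hydroxyl attacks the ipso carbon and the O-methyl oxocarbenium ion is hydrolysed (known ipso-spirocyclisation of para-substituted phenol ethers). The route is rejoined at 3.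

**Further compounds**
F1 | step 3 | (3R)-2,2-dimethyl-3,4-dihydro-2H-chromene-3,6-diol | Oc1ccc2c(c1)C[C@@H](O)C(C)(C)O2
F2 | step 3 | (3R)-3-hydroxy-2,2-dimethyl-3,4-dihydro-2H-chromen-6-yl trifluoromethanesulfonate | O=S(=O)(Oc1ccc2c(c1)C[C@@H](O)C(C)(C)O2)C(F)(F)F
F3 | step 3 | methyl (3R)-3-hydroxy-2,2-dimethyl-3,4-dihydro-2H-chromene-6-carboxylate | COC(=O)c1ccc2c(c1)C[C@@H](O)C(C)(C)O2
F4 | step 3 | (3R)-6-(hydroxymethyl)-2,2-dimethyl-3,4-dihydro-2H-chromen-3-ol | OCc1ccc2c(c1)C[C@@H](O)C(C)(C)O2
F5 | step 8 | diethyl [(3R)-3-hydroxy-2,2-dimethyl-3,4-dihydro-2H-chromen-6-yl]methyl phosphate | CCOP(=O)(OCC)OCc1ccc2c(c1)C[C@@H](O)C(C)(C)O2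
F6 | step 2 | (2R)-1-(4-methoxyphenyl)-3-methylbutane-2,3-diol | COc1ccc(C[C@@H](O)C(C)(C)O)cc1
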